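A small charge of L lets G stand still: theta, on 20 mM, reads 28.1 % and then 28.7 %, while gamma, on 30 mM, falls back to 24.5 %.

| setting | theta | gamma | flask |
|---|---|---|---|
| X | 20 mM | 20 mM | 20 mM |
| L | 20 mM | 30 mM | 40.0 mM |
| remark | run made earlier | run made earlier |  |
| time |  |  | 2.0 h |

| run | time / min | G / % | J / % |
|---|---|---|---|
| theta | 2.00 | 10.3 | 0 |
| theta | 6.00 | 22.5 | 3.0 |
| theta | 25.0 | 28.1 | 11.0 |
| theta | 90.0 | 28.7 | 14.5 |
| gamma | 2.00 | 15.0 | 0.7 |
| gamma | 6.00 | 26.6 | 4.8 |
| gamma | 25.0 | 26.9 | 22.6 |
| gamma | 90.0 | 24.5 | 26.4 |

(readings scatter by 0.5 percentage points)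

- the best time, 2.0 h at the latest, for G
- the amount of G, in percent of the X charged, at that time

The first readings of G stand in the ratio 1.46 and the charges of L in 1.50, so I take L as the clock of the making of G. If L also carries the loss of G, it cancels from the selectivity factor, and with X held, more L reaches the same height sooner. So I carry the ceiling of G, the mean of theta's last two readings, 28.4 %.

My bracket on height runs from gamma's highest reading, 26.9 %, up to theta's highest, 28.7 %, plus a scatter of 0.5 percentage points. Gamma reads 26.6 % at 6.00 min and 26.9 % at 25.0 min, and lower at both ends of the run, so I place its peak between these two readings, which may straddle it and stand below it. Scaled by the charges of L, that gives 0.0750 h to 0.312 h, and the middle in logarithms is 0.153 h.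

The forecast says 0.17 h and 26 %, holding that “more L favours over-reaction”. Its time lies inside my bracket, its height just below it.

The flask gives 28.1 % at 0.122 h, inside both brackets, and the forecast's time is late by a factor of 1.39.

    L + Q → J + Z (k = 0.170 L mol⁻¹ s⁻¹)
    X + L → G + Z (k = 0.0582 L mol⁻¹ s⁻¹)
    L + J → E (k = 0.0199 L mol⁻¹ s⁻¹)
    L + G → Q + Z (k = 0.0959 L mol⁻¹ s⁻¹)

Theta's own top, without the scatter, is 28.1 %, level with the flask. The ceiling stands 0.30 points above the flask's value.

Take L up to 100 mM with X unchanged: the ceiling says 28.4 % again. The computed top there is 28.1 %.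

The readings are simulated on assumed constants, noise included.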